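**Retrosynthetic overview**
- Target ⇒ (−)-β-caryophyllene + an acyl enetrione (1-oxadiene). One intermolecular oxa-Diels–Alder reaction across the E-configured C4=C5 bond closes the dihydropyran ring and sets C4, C5 and C1′ under control of the purchased C1/C9 centres.
- Enetrione ⇒ Knoevenagel condensation, in the same flask, of syncarpic acid with 3-methyl-2-oxobutanal.
- Syncarpic acid ⇒ deacetylation of acetylsyncarpic acid ⇐ exhaustive C-methylation of 2,4,6-trihydroxyacetophenone; the keto-aldehyde ⇐ SeO2 oxidation of 3-methylbutan-2-one.
- Ring order: the cyclohexanetrione ring comes first (dearomatised phloroglucinol core); the cyclobutane and nine-membered rings are bought in caryophyllene; the dihydropyran ring is formed last.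

Assumption: syncarpic acid and 3-methyl-2-oxobutanal are treated as non-stock items and are made from bulk chemicals; natural (−)-β-caryophyllene (1R,9S) is bought.

Caryophyllane numbering is used for the target: C1/C9 are the cyclobutane ring-fusion carbons, C4 is the methyl-bearing olefinic carbon, C5 is the olefinic CH, C8 carries the exocyclic methylene, and C1′ is the methine carrying the 2-methylpropanoyl group.

**Step 1**
Reactants: 1 2,4,6-trihydroxyacetophenone
Product: 2 2-acetyl-4,4,6,6-tetramethylcyclohexane-1,3,5-trione (acetylsyncarpic acid, drawn as its enol)
Conditions: MeI (6 equiv), NaOMe (6 equiv), MeOH, 0 °C to reflux; aq. HCl work-up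
Reagents that add atoms: iodomethane, CI
Why: Exhaustive dearomatising enolate C-methylation of the phloroglucinol nucleus; the acetyl group blocks one ring carbon, so the four methyl groups go pairwise onto the two free ring carbons and lock the ring as the cyclohexanetrione (no stereocentre formed).

**Step 2**
Reactants: 2 2-acetyl-4,4,6,6-tetramethylcyclohexane-1,3,5-trione
Product: 3 syncarpic acid (2,2,4,4-tetramethylcyclohexane-1,3,5-trione)
Conditions: 6 M aq. HCl, reflux
Reagents that add atoms: none
Why: Acid-mediated retro-Claisen deacylation of the tricarbonyl methine cleaves the exocyclic acetyl group as acetic acid, while the gem-dimethyl-blocked ring carbonyls cannot fragment (no stereocentre involved).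

**Step 3**
Reactants: 4 3-methylbutan-2-one
Product: 5 3-methyl-2-oxobutanal (isopropylglyoxal)
Conditions: SeO2 (1.0 equiv), 1,4-dioxane/H2O, reflux; distillation, used fresh
Reagents that add atoms: selenium dioxide, O=[Se]=O
Why: Riley oxidation takes the α-methyl group of the methyl ketone to the aldehyde through its enol, and the tertiary α′-carbon cannot be carried to a carbonyl (no stereocentre formed).

**Step 4**
Reactants: 3 syncarpic acid; 5 3-methyl-2-oxobutanal; 6 (−)-β-caryophyllene
Product: 8 Tomentodione R, via enetrione 7 (not isolated)
Conditions: ethylenediammonium diacetate (10 mol %), 5 (1.2 equiv), 6 (3 equiv), toluene/MeCN, 60 °C, slow addition of 3; SiO2 chromatography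
Reagents that add atoms: none
Why: Domino Knoevenagel condensation/inverse-electron-demand oxa-Diels–Alder reaction, in which 7 adds as a 1-oxadiene across the strained E-C4=C5 bond of 6 (the exocyclic methylene is much less reactive) with C5 attacking the doubly activated exocyclic CH and the dione oxygen closing on the more substituted C4; suprafacial addition to the exposed outer face of the trans-olefin (the face that also gives natural caryophyllene β-oxide) sets 4R,5S with a trans ring fusion under control of the bought C1/C9 centres, and the transition state with C5–H under the diene and the isobutyryl group outside is expected to favour 1′S (acyl pseudo-equatorial, cis to H-5, trans to the C4 methyl), though the C1′ epimer and minor face isomers will co-form and are removed by chromatography.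

**Compound list**
1 | 2,4,6-trihydroxyacetophenone | CC(=O)c1c(O)cc(O)cc1O | starting material
2 | 2-acetyl-4,4,6,6-tetramethylcyclohexane-1,3,5-trione (enol form) | CC(=O)C1=C(O)C(C)(C)C(=O)C(C)(C)C1=O | intermediate
3 | syncarpic acid, 2,2,4,4-tetramethylcyclohexane-1,3,5-trione | CC1(C)C(=O)CC(=O)C(C)(C)C1=O | intermediate
4 | 3-methylbutan-2-one | CC(=O)C(C)C | starting material
5 | 3-methyl-2-oxobutanal | CC(C)C(=O)C=O | intermediate
6 | (−)-β-caryophyllene, (1R,4E,9S)-4,11,11-trimethyl-8-methylidenebicyclo[7.2.0]undec-4-ene | C=C1CC/C=C(\C)CC[C@@H]2[C@@H]1CC2(C)C | starting material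
7 | 2-(3-methyl-2-oxobutylidene)-4,4,6,6-tetramethylcyclohexane-1,3,5-trione | CC(C)C(=O)C=C1C(=O)C(C)(C)C(=O)C(C)(C)C1=O | intermediate
8 | Tomentodione R, (1R,4R,5S,9S,1′S) dihydropyran adduct: ether O on C4 (bearing CH3), C5–H bonded to C1′, C1′ carrying 2-methylpropanoyl cis to H-5 and trans to the C4 methyl, C8 exocyclic methylene retained | C=C1CC[C@H]2[C@H](C(=O)C(C)C)C3=C(O[C@]2(C)CC[C@@H]2[C@@H]1CC2(C)C)C(C)(C)C(=O)C(C)(C)C3=O | target

**Total step count:** 4
**Longest linear sequence:** 3 steps (steps 1, 2, 4)

**Steps most likely to fail**

Step 4 (stereochemical outcome at C1′). The kinetic ratio may favour the wrong C1′ epimer. The fallback sets out from 7, generated as in step 4 in the presence of 6, and replaces kinetic control by thermodynamic control. The whole 4R,5S adduct fraction, including 1′-epi-tomentodione R F1, is not separated but heated with DBU (0.5 equiv) in toluene at 80 °C. C1′–H is α to the isobutyryl ketone and its enolate is conjugated with the vinylogous ester, so this centre alone equilibrates. The epimer with the pseudo-equatorial acyl group, free of the 1,3-diaxial contact with the C4 methyl, should be favoured, and the fallback comes back to the route at 8.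

Step 3 (Riley oxidation: over-oxidation, attack at the isopropyl methine, selenium residues). The fallback sets out from 4 and installs the aldehyde by halogenation and oxygen transfer instead. Br2 in MeOH at 0–10 °C brominates the methyl group selectively to give 1-bromo-3-methylbutan-2-one F2. Kornblum oxidation in DMSO at room temperature then gives the glyoxal, and the fallback comes back to the route at 5.

Step 1 (incomplete, excessive or O-methylation in the fourfold alkylation). The fallback sets out from 4 and builds the trione ring by acylation instead of dearomatisation. The kinetic enolate of 4 (LiN(iPr)2, THF, −78 °C) is acylated by dimethyl 2,2-dimethylmalonate in a crossed Claisen condensation to give methyl 2,2,6-trimethyl-3,5-dioxoheptanoate F3. Its diketone dianion (further LiN(iPr)2, −78 °C to room temperature) closes by Dieckmann-type acylation through the tertiary γ-carbon onto the ester. This bypasses step 2, and the fallback comes back to the route at 3.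

**Further compounds**
F1 | step 4 | 1′-epi-tomentodione R | C=C1CC[C@H]2[C@@H](C(=O)C(C)C)C3=C(O[C@]2(C)CC[C@@H]2[C@@H]1CC2(C)C)C(C)(C)C(=O)C(C)(C)C3=O
F2 | step 3 | 1-bromo-3-methylbutan-2-one | CC(C)C(=O)CBr
F3 | step 1 | methyl 2,2,6-trimethyl-3,5-dioxoheptanoate | COC(=O)C(C)(C)C(=O)CC(=O)C(C)C
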